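## Retrosynthetic overview

1. Target ⇒ achiral isocoumarin ester + H2O. The hemiketal C3–O bond is the key disconnection. A catalytic enantioselective hydration (proton to C4, water to C3) sets C4 and C3 in the last step.
2. Isocoumarin ester ⇒ 3-(chloromethyl)isocoumarin + 2,4-dihydroxy-5,6-dimethylbenzoic acid. The ester CH2–O bond comes from carboxylate alkylation, with no protecting groups on either half.
3. 3-(Chloromethyl)isocoumarin ⇒ aryl chloromethyl ketone, by demethylation and lactone C–O closure. The ketone ⇒ permethylated toluate, by two lateral lithiations (MeI, then a chloroacetyl Weinreb amide).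
4. The permethylated toluate and the acyl half are the same building block, made by carboxylation of 4,5-dimethylresorcinol.
5. Ring order: both benzene rings are bought. The only ring built is the pyranone ring, which is closed in step 5 and turned into the lactol ring in step 7.

Assumption: 4,5-dimethylresorcinol is taken as a catalogue chemical, and the step 7 catalyst is used as the enantiomer that gives 4S.

## Route

Step 1
Reactants: 1 4,5-dimethylresorcinol (4,5-dimethylbenzene-1,3-diol)
Product: 2 2,4-dihydroxy-5,6-dimethylbenzoic acid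
Conditions: MeOMgOCO2Me (2 M in DMF, 6 equiv), 120 °C, 3 h; then cold 2 M HCl
Reagents that add atoms: methoxymagnesium methyl carbonate, CO[Mg]OC(=O)OC
Why: Kolbe–Schmitt-type ortho-carboxylation with Stiles' reagent delivers CO2 inside a magnesium phenoxide chelate to C6 (ortho to one hydroxyl, para to the other, not between the two oxygens), which is the regiochemistry known for 5-alkylresorcinols, and the magnesium salicylate is safe from decarboxylation until the cold acid quench.

Step 2
Reactants: 2 2,4-dihydroxy-5,6-dimethylbenzoic acid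
Product: 3 methyl 2,4-dimethoxy-5,6-dimethylbenzoate
Conditions: MeI (4.5 equiv), K2CO3 (4.5 equiv), DMF, 50 °C
Reagents that add atoms: iodomethane, CI
Why: Exhaustive SN2 O-methylation (carboxylate alkylation plus Williamson ether synthesis) with excess MeI in warm DMF also methylates the hydrogen-bonded 2-OH and gives the fully masked ortho-toluate needed for the carbanion steps.

Step 3
Reactants: 3 methyl 2,4-dimethoxy-5,6-dimethylbenzoate
Product: 5 methyl 6-ethyl-2,4-dimethoxy-5-methylbenzoate, via lateral benzyllithium 4 (not isolated)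
Conditions: LiN(iPr)2 (1.15 equiv), THF, −78 °C; MeI (1.5 equiv), −78 to 0 °C
Reagents that add atoms: iodomethane, CI
Why: Lateral lithiation of an ortho-toluate followed by SN2 methylation works because only the 6-methyl group is conjugated to the ester, so the base deprotonates there and not at the 5-methyl group, and the doubly ortho-substituted ester is too hindered to self-condense.

Step 4
Reactants: 5 methyl 6-ethyl-2,4-dimethoxy-5-methylbenzoate; 6 2-chloro-N-methoxy-N-methylacetamide
Product: 9 (±)-methyl 6-(4-chloro-3-oxobutan-2-yl)-2,4-dimethoxy-5-methylbenzoate, via secondary benzyllithium 7 (not isolated), via tetrahedral lithium adduct 8 (not isolated)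
Conditions: LiN(iPr)2 (1.2 equiv), THF, −78 °C, 1 h; 6 (1.3 equiv), −78 °C; 1 M HCl quench
Reagents that add atoms: none
Why: In this second lateral lithiation and Weinreb ketone synthesis the chelated adduct 8 holds until the acid quench, so there is no over-addition and the α-chloroketone never meets base, and C4 is formed racemic on purpose because it is flattened in step 5 and set in step 7.

Step 5
Reactants: 9 (±)-methyl 6-(4-chloro-3-oxobutan-2-yl)-2,4-dimethoxy-5-methylbenzoate
Product: 11 3-(chloromethyl)-8-hydroxy-6-methoxy-4,5-dimethyl-1H-isochromen-1-one, via racemic chloromethyl lactol 10 (not isolated)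
Conditions: BCl3 (3 equiv), CH2Cl2, −78 °C to rt; H2O quench, crude; (CF3CO)2O (2 equiv), CH2Cl2, 0 °C to rt
Reagents that add atoms: none
Why: In this chelation-controlled BCl3 cleavage and dehydrative enol lactonisation, chloride attacks only the two O-methyl groups activated by boron bound to the ester carbonyl (ortho ether and hindered ester, the para methoxy stays), the freed keto acid closes to lactol 10, and (CF3CO)2O removes water irreversibly toward C4 to give the conjugated tetrasubstituted enol lactone, which forms the lactone C–O ring bond, pays for the 4-Me/5-Me peri strain and erases the racemic centre.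

Step 6
Reactants: 11 3-(chloromethyl)-8-hydroxy-6-methoxy-4,5-dimethyl-1H-isochromen-1-one; 2 2,4-dihydroxy-5,6-dimethylbenzoic acid
Product: 12 (8-hydroxy-6-methoxy-4,5-dimethyl-1-oxo-1H-isochromen-3-yl)methyl 2,4-dihydroxy-5,6-dimethylbenzoate
Conditions: KHCO3 (1.1 equiv), NaI (10 mol %), dry DMF, 35 °C
Reagents that add atoms: none
Why: In this carboxylate SN2 alkylation with Finkelstein (iodide) assistance, KHCO3 deprotonates only the carboxylic acid and none of the three phenols, and the allylic-type primary chloride reacts at CH2, so the ester C–O bond joining the halves forms without protecting groups.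

Step 7
Reactants: 12 (8-hydroxy-6-methoxy-4,5-dimethyl-1-oxo-1H-isochromen-3-yl)methyl 2,4-dihydroxy-5,6-dimethylbenzoate
Product: 14 [(3R,4S)-3,8-dihydroxy-6-methoxy-4,5-dimethyl-1-oxo-3,4-dihydro-1H-isochromen-3-yl]methyl 2,4-dihydroxy-5,6-dimethylbenzoate, via acyl oxocarbenium ion 13 (not isolated)
Conditions: the appropriate enantiomer of the IDPi acid, HN[P(=NSO2CF3)(O,O'-binaphthyl)]2 built from two homochiral 3,3'-bis[3,5-bis(trifluoromethyl)phenyl]-1,1'-bi-2-naphthol units (5 mol %), H2O (3 equiv), CHCl3/PhMe 1:1, 0 °C to rt; silica plug, crystallisation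
Reagents that add atoms: water, O
Why: Proposed new method: catalytic enantioselective hydration of a tetrasubstituted enol lactone, in which the confined strong acid delivers its proton to one face of C4 of the twisted, peri-strained C3=C4 bond (rate- and enantio-determining, sets 4S), ion 13 stays paired with the chiral anion and is captured at C3 by water anti to the C4 methyl, and C3, which can equilibrate by ring–chain tautomerism, settles as the anomerically stabilised trans-diaxial 3R lactol (3-OH axial, 4-Me pseudoaxial, acyloxymethyl equatorial), while relief of the 4-Me/5-Me peri strain makes the addition downhill so the back reaction that would erode ee is slow; the closest known reaction types are chiral Brønsted acid catalysed protonation of silyl enol ethers and ketene acetals, IDPi-catalysed asymmetric hydroalkoxylation and hydrolactonisation of alkenes, and hydrolytic enantioselective protonation of enol esters under chiral phase-transfer catalysis, none shown for acid-catalysed water addition to an isocoumarin.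

## Compound list

1 | 4,5-dimethylresorcinol | Cc1c(C)cc(O)cc1O | starting material
2 | 2,4-dihydroxy-5,6-dimethylbenzoic acid | OC(=O)c1c(O)cc(O)c(C)c1C | intermediate
3 | methyl 2,4-dimethoxy-5,6-dimethylbenzoate | COC(=O)c1c(OC)cc(OC)c(C)c1C | intermediate
4 | [3,5-dimethoxy-2-(methoxycarbonyl)-6-methylbenzyl]lithium | [Li]Cc1c(C)c(OC)cc(OC)c1C(=O)OC | intermediate
5 | methyl 6-ethyl-2,4-dimethoxy-5-methylbenzoate | COC(=O)c1c(OC)cc(OC)c(C)c1CC | intermediate
6 | 2-chloro-N-methoxy-N-methylacetamide | CON(C)C(=O)CCl | starting material
7 | {1-[3,5-dimethoxy-2-(methoxycarbonyl)-6-methylphenyl]ethyl}lithium (racemic) | [Li]C(C)c1c(C)c(OC)cc(OC)c1C(=O)OC | intermediate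
8 | lithium 1-chloro-3-[3,5-dimethoxy-2-(methoxycarbonyl)-6-methylphenyl]-2-[methoxy(methyl)amino]butan-2-olate (stereoisomer mixture) | COC(=O)c1c(OC)cc(OC)c(C)c1C(C)C(CCl)(O[Li])N(C)OC | intermediate
9 | (±)-methyl 6-(4-chloro-3-oxobutan-2-yl)-2,4-dimethoxy-5-methylbenzoate (racemic) | COC(=O)c1c(OC)cc(OC)c(C)c1C(C)C(=O)CCl | intermediate
10 | (±)-3-(chloromethyl)-3,8-dihydroxy-6-methoxy-4,5-dimethylisochroman-1-one (racemic, ring form of the keto acid) | COc1cc(O)c2c(c1C)C(C)C(O)(CCl)OC2=O | intermediate
11 | 3-(chloromethyl)-8-hydroxy-6-methoxy-4,5-dimethyl-1H-isochromen-1-one | COc1cc(O)c2c(c1C)C(C)=C(CCl)OC2=O | intermediate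
12 | (8-hydroxy-6-methoxy-4,5-dimethyl-1-oxo-1H-isochromen-3-yl)methyl 2,4-dihydroxy-5,6-dimethylbenzoate | COc1cc(O)c2c(c1C)C(C)=C(COC(=O)c1c(O)cc(O)c(C)c1C)OC2=O | intermediate
13 | (4S)-3-{[(2,4-dihydroxy-5,6-dimethylbenzoyl)oxy]methyl}-8-hydroxy-6-methoxy-4,5-dimethyl-1-oxo-1H,4H-isochromen-2-ium (paired with the IDPi anion) | COc1cc(O)c2c(c1C)[C@H](C)C(COC(=O)c1c(O)cc(O)c(C)c1C)=[O+]C2=O | intermediate
14 | [(3R,4S)-3,8-dihydroxy-6-methoxy-4,5-dimethyl-1-oxo-3,4-dihydro-1H-isochromen-3-yl]methyl 2,4-dihydroxy-5,6-dimethylbenzoate | COc1cc(O)c2c(c1C)[C@H](C)[C@](O)(COC(=O)c1c(O)cc(O)c(C)c1C)OC2=O | target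

## Step count

- Total steps: 7.
- Longest linear sequence: 7 (1 → 2 → 3 → 5 → 9 → 11 → 12 → 14). Acid 2 is used twice, in steps 2 and 6.

## Steps most likely to fail

**Step 7 (the new reaction).**
- The enol ester may be too weakly basic for a useful rate of C4 protonation.
- Water may level the acid.
- Facial selectivity on a tetrasubstituted alkene is unproven.
- Reversible dehydration, or drift to the exocyclic enol ester, could cost ee or rate.

The fallback uses known chemistry only. It sets out from 12 and comes back at 14. Compound 12 is hydrated with an achiral acid (CF3CO2H/H2O/dioxane, rt), which is ordinary acid hydrolysis of an enol lactone under thermodynamic control and gives the trans lactol as the racemate. The racemate is 14 together with its mirror image [(3S,4R)-3,8-dihydroxy-6-methoxy-4,5-dimethyl-1-oxo-3,4-dihydro-1H-isochromen-3-yl]methyl 2,4-dihydroxy-5,6-dimethylbenzoate F1. The two are separated by preparative SFC on an amylose tris(3,5-dimethylphenylcarbamate) phase. F1 is dehydrated back to 12 with (CF3CO)2O and recycled.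

**Step 5.**
- BCl3 may leave the hindered methyl ester untouched or start to attack the para methoxy group.
- The dehydration may stop at, or favour, the strain-free exocyclic chloromethylidene isomer.

The fallback sets out from 5 and comes back at 11. It separates the three events and removes the ester before the C–C bond is made. Compound 5 is saponified (KOH, DMSO/H2O, 100 °C) to 6-ethyl-2,4-dimethoxy-5-methylbenzoic acid F2. F2 is doubly deprotonated (LiN(iPr)2, 2.3 equiv, THF, −78 to 0 °C) and acylated with 6. On acid quench the keto acid closes by itself to (±)-3-(chloromethyl)-3-hydroxy-6,8-dimethoxy-4,5-dimethylisochroman-1-one F3. Treatment with (CF3CO)2O gives 3-(chloromethyl)-6,8-dimethoxy-4,5-dimethyl-1H-isochromen-1-one F4. BCl3 (1.2 equiv, CH2Cl2, −78 °C) then cleaves only the peri 8-O-methyl group and gives 11.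

**Step 4.**
- The hindered, delocalised anion 7 may deprotonate the acidic ClCH2 group of 6 or displace chloride instead of adding to the carbonyl.

The fallback sets out from 5 (through 7) and comes back at 12, skipping 9 and 11. It changes both the C2 building block and the coupling reaction. Anion 7 is acylated with 2-(benzyloxy)-N-methoxy-N-methylacetamide to give (±)-methyl 6-[4-(benzyloxy)-3-oxobutan-2-yl]-2,4-dimethoxy-5-methylbenzoate F5. BCl3 (CH2Cl2, −78 °C to rt) removes the benzyl group together with the two chelated methyl groups and gives (±)-3,8-dihydroxy-3-(hydroxymethyl)-6-methoxy-4,5-dimethylisochroman-1-one F6. Catalytic p-toluenesulfonic acid in toluene under Dean–Stark conditions gives 8-hydroxy-3-(hydroxymethyl)-6-methoxy-4,5-dimethyl-1H-isochromen-1-one F7. Mitsunobu esterification of F7 with acid 2 (PPh3, DIAD, THF, 0 °C) is selective for the carboxylic acid over the phenols, forms the same CH2–O bond and gives 12.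

## Further compounds

F1 | step 7 | [(3S,4R)-3,8-dihydroxy-6-methoxy-4,5-dimethyl-1-oxo-3,4-dihydro-1H-isochromen-3-yl]methyl 2,4-dihydroxy-5,6-dimethylbenzoate | COc1cc(O)c2c(c1C)[C@@H](C)[C@@](O)(COC(=O)c1c(O)cc(O)c(C)c1C)OC2=O
F2 | step 5 | 6-ethyl-2,4-dimethoxy-5-methylbenzoic acid | CCc1c(C)c(OC)cc(OC)c1C(=O)O
F3 | step 5 | (±)-3-(chloromethyl)-3-hydroxy-6,8-dimethoxy-4,5-dimethylisochroman-1-one (racemic) | COc1cc(OC)c2c(c1C)C(C)C(O)(CCl)OC2=O
F4 | step 5 | 3-(chloromethyl)-6,8-dimethoxy-4,5-dimethyl-1H-isochromen-1-one | COc1cc(OC)c2c(c1C)C(C)=C(CCl)OC2=O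
F5 | step 4 | (±)-methyl 6-[4-(benzyloxy)-3-oxobutan-2-yl]-2,4-dimethoxy-5-methylbenzoate (racemic) | COC(=O)c1c(OC)cc(OC)c(C)c1C(C)C(=O)COCc1ccccc1
F6 | step 4 | (±)-3,8-dihydroxy-3-(hydroxymethyl)-6-methoxy-4,5-dimethylisochroman-1-one (racemic) | COc1cc(O)c2c(c1C)C(C)C(O)(CO)OC2=O
F7 | step 4 | 8-hydroxy-3-(hydroxymethyl)-6-methoxy-4,5-dimethyl-1H-isochromen-1-one | COc1cc(O)c2c(c1C)C(C)=C(CO)OC2=O
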